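My unit is one percent of the starting material charged, which in zeta is 5.10 × 10⁻⁴ M. Zeta is the flask asked about, and delta is the earlier run at lower catalyst loading.

in all of them: starting material 0.051 M; coupling partner 1.05 equiv

|  | free catalyst | remark |
|---|---|---|
| zeta | 0.05 mol% | the very flask that is asked about, followed so far |
| delta | 0.025 mol% | run made earlier |
| flask | 0.05 mol% |  |

| run | time / min | target / % | starting material / % |
|---|---|---|---|
| zeta | 12.0 | 5.6 | 94.4 |
| zeta | 25.0 | 10.7 | 89.9 |
| zeta | 40.0 | 17.3 | 82.5 |
| zeta | 50.0 | 22.2 | 78.0 |
| delta | 20.0 | 4.6 | 95.0 |
| delta | 40.0 | 9.4 | 91.6 |
| delta | 60.0 | 12.0 | 87.5 |
| delta | 80.0 | 15.4 | 83.7 |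

(each reading ± 1 percentage point)

- the earlier runs were read with a standard deviation of 1 percentage point
- no earlier run changes the charge of coupling partner; that part of a forecast is a guess

- factor on the rate of making target when 50 % of the starting material are converted if coupling partner is charged twice over
- factor on the rate when 50 % of the starting material are converted if free catalyst is charged at 0.5 mol% instead

Starting material is the limiting reagent in zeta: coupling partner is charged at 0.0536 M, which is more than the 0.051 M of starting material. I therefore keep the ledger on starting material.

At the last zeta reading, the first entry is 78.0 % still unreacted and the second is 22.2 % as target, which together make 100 %. A third entry is starting material held on the catalyst. If each catalyst holds one, that entry is 0.05 mol%, while a reading scatters by 1 percentage point.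

I assume that each starting material converted takes one coupling partner with it. The ledger then gives the partner balance, the concentration of coupling partner left at a conversion x, here taken at 50 %:

partner balance = c_A × (equivalents − x) = 0.0281 M

Here c_A is the starting concentration of starting material. With the partner charged twice over, the same line gives:

partner balance = 0.0816 M

The factor on the rate is therefore 2.91 if the rate is first order in coupling partner, and one if it is zero order. Target rises nearly steadily in zeta, and I commit to that span, leaning towards its low end.

The forecast gives 1.4 (0.9 to 2.8) for doubling the partner and 10 (6 to 13) for the higher catalyst loading. On the partner it says: “The data favour near zero, so about 1.4, which is a guess.” Its high end lies below my 2.91 for first order.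

    coupling partner + free catalyst → catalyst intermediate A (k = 95.0 L mol⁻¹ s⁻¹)
    starting material + catalyst intermediate A → catalyst intermediate B (k = 9.80 L mol⁻¹ s⁻¹)
    catalyst intermediate B → by-product + catalyst intermediate C (k = 0.730 s⁻¹)
    catalyst intermediate C → catalyst intermediate D (k = 0.770 s⁻¹)
    catalyst intermediate D ⇌ free catalyst + target (K = 0.0750 M, k = 0.670 s⁻¹)
    catalyst intermediate D → spent catalyst (k = 2.00 × 10⁻⁴ s⁻¹)

The flask gives 1.05 for doubling the partner and 14.0 for the higher catalyst loading, so the partner factor lies below the 2.91 of first order. After 2.00 h, free catalyst, the form that takes up coupling partner, stands at 3.03 % of the catalyst charged. After 20.0 h, 0.467 % of the starting material is left, so the partner balance, carried on from 0.0281 M, leaves 5.21 % of the partner's own charge, and the flask holds 5.19 %.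

(Readings and results come from a simulation on assumed constants.)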